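## Retrosynthetic overview

1. The target is epioritin-(4β→6)-oritin-4α-ol. The upper unit has rings A (benzo), B (2-aryl) and C (pyran); the lower unit has rings D, E and F in the same sense. Flavan numbering is used, and α is the pyran face that carries the 2-aryl group.
2. The key disconnection is C4 (ring C)–C6 (ring D). It is made biomimetically: a flavan-4-yl cation is released from a 2,3-cis-3α,4α-epoxyflavan formed in the flask from a bromohydrin, and ring D of a protected flavan-3,4-diol captures it.
3. Enabling feature: C4 of ring C is benzylic, para (through C4a) to O7 and conjugated with O1 of ring A, so a C4–O bond ionises to a quinone-methide-type cation. C6 of ring D is the only free CH that is both ortho to O7 and para to O1. The 2-aryl group and O3 of ring C both lie on the α face, so only the β face of C4 is open.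
4. Both halves come from one silyl enol ether of one (2S)-flavanone. Dioxirane then hydride gives the 2,3-trans-3,4-trans diol, and NBS then hydride gives the bromohydrin. C2 is the only stereocentre set by catalysis, and the other five are relayed from it.
5. Ring order: rings A/D and B/E are bought. The pyranone (future rings C and F) is closed at the chromone stage. A temporary disiloxane ring on the ring F diol and a transient oxirane on ring C are both removed again.

Key step: step 10

Assumption: the (S)-biaryl diphosphine is taken to give (2S)-6, by analogy with the usual sense of induction of (S)-biaryl diphosphines in rhodium-catalysed 1,4-additions to cyclic enones; if the sense is opposite, the (R)-ligand is used.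

## Route

Step 1
Reactants: 1 2',3',4'-trihydroxyacetophenone (gallacetophenone)
Product: 2 1-[3,4-bis(benzyloxy)-2-hydroxyphenyl]ethan-1-one
Conditions: BnBr (2.05 equiv), K2CO3 (2.2 equiv), DMF, 25 °C
Reagents that add atoms: benzyl bromide, BrCc1ccccc1
Why: Williamson ether synthesis; the 2-OH is tied up in a hydrogen bond to the acetyl carbonyl and is the least reactive of the three, so two equivalents of benzyl bromide should alkylate only O3 and O4.

Step 2
Reactants: 2 1-[3,4-bis(benzyloxy)-2-hydroxyphenyl]ethan-1-one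
Product: 4 7,8-bis(benzyloxy)-4H-chromen-4-one, via enaminone 3 (not isolated)
Conditions: Me2NCH(OMe)2, toluene, 100 °C; evaporate; conc. HCl, CH2Cl2, 40 °C
Reagents that add atoms: N,N-dimethylformamide dimethyl acetal, COC(OC)N(C)C
Why: Enaminone condensation at the acetyl CH3, followed by acid-induced addition–elimination of the free phenol with loss of dimethylamine, is the standard chromone synthesis and closes the pyranone ring.

Step 3
Reactants: 4 7,8-bis(benzyloxy)-4H-chromen-4-one; 5 [4-(benzyloxy)phenyl]boronic acid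
Product: 6 (2S)-7,8-bis(benzyloxy)-2-[4-(benzyloxy)phenyl]chroman-4-one (2-aryl α)
Conditions: [Rh(OH)(cod)]2 (1.5 mol %), (S)-2,2'-bis[bis(3,4,5-trifluorophenyl)phosphino]-6,6'-dimethoxy-1,1'-biphenyl (3.3 mol %), 5 (2 equiv), toluene/H2O 10:1, 25 °C
Reagents that add atoms: none
Why: Hayashi–Miyaura asymmetric 1,4-addition of an arylrhodium species to the chromone C2=C3 bond, a reaction type shown on chromones with electron-poor biaryl diphosphines; the ligand selects the enone face and sets C2, and the base-free medium avoids retro-oxa-Michael racemisation.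

Step 4
Reactants: 6 (2S)-7,8-bis(benzyloxy)-2-[4-(benzyloxy)phenyl]chroman-4-one
Product: 7 (2S)-7,8-bis(benzyloxy)-2-[4-(benzyloxy)phenyl]-4-(trimethylsilyloxy)-2H-chromene
Conditions: Me3SiOTf (1.2 equiv), Et3N (1.5 equiv), CH2Cl2, 0 °C
Reagents that add atoms: trimethylsilyl trifluoromethanesulfonate, C[Si](C)(C)OS(=O)(=O)C(F)(F)F
Why: Soft enolisation with a silyl triflate and an amine traps the ketone as its silyl enol ether without a free enolate, so the ring opening to the chalcone that would racemise C2 is avoided.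

Step 5
Reactants: 7 (2S)-7,8-bis(benzyloxy)-2-[4-(benzyloxy)phenyl]-4-(trimethylsilyloxy)-2H-chromene
Product: 9 (2R,3R)-7,8-bis(benzyloxy)-2-[4-(benzyloxy)phenyl]-3-hydroxychroman-4-one (2,3-trans; 3β-OH), via silyloxy epoxide 8 (not isolated)
Conditions: dimethyldioxirane (acetone solution, 1.1 equiv), CH2Cl2, −40 to 0 °C; then 10% aq. citric acid, THF, 0 °C
Reagents that add atoms: dimethyldioxirane, CC1(C)OO1
Why: Rubottom oxidation; the dioxirane should attack the enol ether on the face anti to the 2-aryl group, and hydrolysis of the silyloxy epoxide gives the diequatorial 2,3-trans 3-hydroxyflavanone, which is also the thermodynamically preferred isomer.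

Step 6
Reactants: 9 (2R,3R)-7,8-bis(benzyloxy)-2-[4-(benzyloxy)phenyl]-3-hydroxychroman-4-one
Product: 10 (2R,3S,4R)-7,8-bis(benzyloxy)-2-[4-(benzyloxy)phenyl]chromane-3,4-diol (tri-O-benzyl-oritin-4α-ol; 2,3-trans-3,4-trans)
Conditions: NaBH4, MeOH/THF, 0 °C
Reagents that add atoms: none
Why: Borohydride reduction of a 2,3-trans-dihydroflavonol; axial hydride delivery to C4 from the β face gives the equatorial 4α-OH, which is the established outcome for this substrate class.

Step 7
Reactants: 10 (2R,3S,4R)-7,8-bis(benzyloxy)-2-[4-(benzyloxy)phenyl]chromane-3,4-diol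
Product: 11 3,4-O-(1,1,3,3-tetraisopropyldisiloxane-1,3-diyl) derivative of 10 (3β-O and 4α-O bridged in a seven-membered ring)
Conditions: (iPr2SiCl)2O (1.1 equiv), imidazole (4 equiv), DMF, 0 °C to rt
Reagents that add atoms: 1,3-dichloro-1,1,3,3-tetraisopropyldisiloxane, CC(C)[Si](Cl)(C(C)C)O[Si](Cl)(C(C)C)C(C)C
Why: Disiloxanediyl protection of a trans-diequatorial 1,2-diol; the temporary ring masks both hydroxyls against O-alkylation, makes the C4–O bond of ring F a poor leaving group and screens C5 of ring D.

Step 8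
Reactants: 7 (2S)-7,8-bis(benzyloxy)-2-[4-(benzyloxy)phenyl]-4-(trimethylsilyloxy)-2H-chromene
Product: 12 (2R,3R)-3-bromo-7,8-bis(benzyloxy)-2-[4-(benzyloxy)phenyl]chroman-4-one (2,3-trans; 3β-Br)
Conditions: NBS (1.02 equiv), THF, −78 °C, dark
Reagents that add atoms: N-bromosuccinimide, O=C1CCC(=O)N1Br
Why: Electrophilic α-bromination of a silyl enol ether under neutral conditions; the enol ether is by far the most nucleophilic site, and bromine should enter anti to the 2-aryl group to give the equatorial 3β-bromide.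

Step 9
Reactants: 12 (2R,3R)-3-bromo-7,8-bis(benzyloxy)-2-[4-(benzyloxy)phenyl]chroman-4-one
Product: 13 (2R,3S,4R)-3-bromo-7,8-bis(benzyloxy)-2-[4-(benzyloxy)phenyl]chroman-4-ol (3β-Br, 4α-OH; trans-bromohydrin)
Conditions: NaBH4, CeCl3·7H2O, MeOH/THF, −40 °C
Reagents that add atoms: none
Why: Luche reduction; the small hydride should add axially to C4 from the β face of the conformer with equatorial 2-aryl and 3-bromo groups, as with equatorial α-bromocyclohexanones, and the cold medium buffered by trivalent cerium should outrun loss of HBr to the flavone.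

Step 10
Reactants: 13 (2R,3S,4R)-3-bromo-7,8-bis(benzyloxy)-2-[4-(benzyloxy)phenyl]chroman-4-ol; 11 3,4-O-(tetraisopropyldisiloxanediyl)-tri-O-benzyl-oritin-4α-ol
Product: 15 hexa-O-benzyl-epioritin-(4β→6)-[3,4-O-(tetraisopropyldisiloxanediyl)oritin-4α-ol], via cis-epoxide 14 (not isolated)
Conditions: 13, KN(SiMe3)2 (1.02 equiv), toluene, −20 °C to rt; the suspension is then added slowly to 11 (2.5 equiv) in CH2Cl2/(CF3)2CHOH 3:1, −40 to 0 °C
Reagents that add atoms: none
Why: Proposed new method: the potassium alkoxide of 13 should displace the 3β-bromide from the ring-flipped diaxial conformer, which inverts C3 and moves the former carbonyl oxygen to the α face (2,3-cis), and in hexafluoroisopropanol the strained C4–O bond of 14 should then ionise under hydrogen-bond assistance, because C4 is para through C4a to O7 and conjugated with O1 of ring A, to the quinone-methide-type flavan-4-yl cation presumed for proanthocyanidin biosynthesis, which C6 of ring D of 11 traps in a Friedel–Crafts alkylation. The closest known reaction types are the fluoroalcohol-promoted Friedel–Crafts opening of styrene-type oxides by alkoxyarenes, the spontaneous C4 solvolysis of 7-alkoxychromene 3,4-oxides made from bromohydrins, and the coupling of 4-oxygenated or 4-thio flavan-3-ols with flavanoid benzo rings; the new element is a 3,4-epoxyflavan as donor for an interflavanyl bond. The only ring closed is the transient oxirane (3-exo-tet), which is opened again in the same flask, so no new ring remains in 15. C3 is controlled by the stereospecific inversion at the C–Br bond, and C4 by the 2-aryl group and O3, which both occupy the α face and leave only the β face open (trans-diaxial opening, Fürst–Plattner rule), the normal outcome for 2,3-cis flavan-4-yl cations. The regioselectivity needed is C6 over C5 of ring D, and it is secured because C6 is ortho to O7 and para to O1 whereas C5 is activated only by the twisted O8 and is screened by the peri disiloxane ring. The chemoselectivity needed is ionisation of 14 alone without oligomerisation, and it is secured because the silylated C4–O bond of 11 is unstrained and inert without acid, its hydroxyls cannot form ethers, the axial C3–O and equatorial H3 of the cation disfavour the 1,2-hydride shift to the flavan-3-one, and slow addition to excess recoverable 11 keeps ring A of 14 and of 15 from competing.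

Step 11
Reactants: 15 hexa-O-benzyl-epioritin-(4β→6)-[3,4-O-(tetraisopropyldisiloxanediyl)oritin-4α-ol]
Product: 16 epioritin-(4β→6)-[3,4-O-(tetraisopropyldisiloxanediyl)oritin-4α-ol] (six free phenols)
Conditions: H2 (1 atm), Pd(OH)2/C, THF/MeOH, rt
Reagents that add atoms: none
Why: Catalytic hydrogenolysis of aryl benzyl ethers, the usual final debenzylation of proanthocyanidins; the benzylic C4–O bond of ring F stays shielded as a hindered silyl ether, and the interflavanyl C–C and C2–O1 bonds are inert under neutral conditions.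

Step 12
Reactants: 16 epioritin-(4β→6)-[3,4-O-(tetraisopropyldisiloxanediyl)oritin-4α-ol]
Product: 17 epioritin-(4β→6)-oritin-4α-ol (upper unit 2R,3R,4S; lower unit 2R,3S,4R)
Conditions: Et3N·3HF, THF, 0 °C to rt, argon
Reagents that add atoms: none
Why: Fluoride-induced Si–O cleavage in a weakly acidic, oxygen-free medium; it touches no stereocentre and avoids the phenoxides that would lead to quinone methides or to air oxidation of the 7,8-dihydroxy rings.

## Compound list

1 | 2',3',4'-trihydroxyacetophenone | CC(=O)c1ccc(O)c(O)c1O | starting material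
2 | 1-[3,4-bis(benzyloxy)-2-hydroxyphenyl]ethan-1-one | CC(=O)c1ccc(OCc2ccccc2)c(OCc2ccccc2)c1O | intermediate
3 | (E)-1-[3,4-bis(benzyloxy)-2-hydroxyphenyl]-3-(dimethylamino)prop-2-en-1-one | CN(C)/C=C/C(=O)c1ccc(OCc2ccccc2)c(OCc2ccccc2)c1O | intermediate
4 | 7,8-bis(benzyloxy)-4H-chromen-4-one | O=c1ccoc2c1ccc(OCc1ccccc1)c2OCc1ccccc1 | intermediate
5 | [4-(benzyloxy)phenyl]boronic acid | OB(O)c1ccc(OCc2ccccc2)cc1 | starting material
6 | (2S)-7,8-bis(benzyloxy)-2-[4-(benzyloxy)phenyl]chroman-4-one | c1cc2c(c(OCc3ccccc3)c1OCc4ccccc4)O[C@H](c5ccc(OCc6ccccc6)cc5)CC2=O | intermediate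
7 | (2S)-7,8-bis(benzyloxy)-2-[4-(benzyloxy)phenyl]-4-(trimethylsilyloxy)-2H-chromene | c1cc2c(c(OCc3ccccc3)c1OCc4ccccc4)O[C@H](c5ccc(OCc6ccccc6)cc5)C=C2O[Si](C)(C)C | intermediate
8 | 3β,4β-epoxy-4α-(trimethylsilyloxy) derivative of the tri-O-benzyl flavan (oxirane anti to the 2-aryl group) | c1cc2c(c(OCc3ccccc3)c1OCc4ccccc4)O[C@H](c5ccc(OCc6ccccc6)cc5)[C@H]7O[C@@]27O[Si](C)(C)C | intermediate
9 | (2R,3R)-7,8-bis(benzyloxy)-2-[4-(benzyloxy)phenyl]-3-hydroxychroman-4-one | c1cc2c(c(OCc3ccccc3)c1OCc4ccccc4)O[C@H](c5ccc(OCc6ccccc6)cc5)[C@@H](O)C2=O | intermediate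
10 | (2R,3S,4R)-7,8-bis(benzyloxy)-2-[4-(benzyloxy)phenyl]chromane-3,4-diol | c1cc2c(c(OCc3ccccc3)c1OCc4ccccc4)O[C@H](c5ccc(OCc6ccccc6)cc5)[C@@H](O)[C@@H]2O | intermediate
11 | 3,4-O-(1,1,3,3-tetraisopropyldisiloxane-1,3-diyl) derivative of 10 | c1cc2c(c(OCc3ccccc3)c1OCc4ccccc4)O[C@H](c5ccc(OCc6ccccc6)cc5)[C@@H](O[Si]7(C(C)C)C(C)C)[C@@H]2O[Si](C(C)C)(C(C)C)O7 | intermediate
12 | (2R,3R)-3-bromo-7,8-bis(benzyloxy)-2-[4-(benzyloxy)phenyl]chroman-4-one | c1cc2c(c(OCc3ccccc3)c1OCc4ccccc4)O[C@H](c5ccc(OCc6ccccc6)cc5)[C@@H](Br)C2=O | intermediate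
13 | (2R,3S,4R)-3-bromo-7,8-bis(benzyloxy)-2-[4-(benzyloxy)phenyl]chroman-4-ol | c1cc2c(c(OCc3ccccc3)c1OCc4ccccc4)O[C@H](c5ccc(OCc6ccccc6)cc5)[C@@H](Br)[C@@H]2O | intermediate
14 | 2,3-cis-3α,4α-epoxy-7,8-bis(benzyloxy)-2-[4-(benzyloxy)phenyl]chromane (oxirane on the face of the 2-aryl group) | c1cc2c(c(OCc3ccccc3)c1OCc4ccccc4)O[C@H](c5ccc(OCc6ccccc6)cc5)[C@@H]7O[C@H]27 | intermediate
15 | hexa-O-benzyl-epioritin-(4β→6)-[3,4-O-(tetraisopropyldisiloxanediyl)oritin-4α-ol] | c8ccccc8COc1ccc([C@H]2Oc3c(ccc(OCc8ccccc8)c3OCc8ccccc8)[C@H](c4cc5c(c(OCc8ccccc8)c4OCc8ccccc8)O[C@H](c6ccc(OCc8ccccc8)cc6)[C@@H](O[Si]7(C(C)C)C(C)C)[C@@H]5O[Si](C(C)C)(C(C)C)O7)[C@H]2O)cc1 | intermediate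
16 | epioritin-(4β→6)-[3,4-O-(tetraisopropyldisiloxanediyl)oritin-4α-ol] | Oc1ccc([C@H]2Oc3c(ccc(O)c3O)[C@H](c4cc5c(c(O)c4O)O[C@H](c6ccc(O)cc6)[C@@H](O[Si]7(C(C)C)C(C)C)[C@@H]5O[Si](C(C)C)(C(C)C)O7)[C@H]2O)cc1 | intermediate
17 | epioritin-(4β→6)-oritin-4α-ol | Oc1ccc([C@H]2Oc3c(ccc(O)c3O)[C@H](c3cc4c(c(O)c3O)O[C@H](c3ccc(O)cc3)[C@@H](O)[C@@H]4O)[C@H]2O)cc1 | target

## Step count and risks

Total step count: 12. Longest linear sequence: 10 (steps 1 to 7, then 10 to 12).

**1. Step 10.** The labile epoxide may rearrange by hydride shift, or oligomerise through its own ring A, faster than ring D captures it.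
- The fallback sets out from 13 and comes back at 15.
- Epoxide 14 is generated from 13 with KN(SiMe3)2 as before. It is then quenched in the basic medium, where it is stable, with potassium phenylmethanethiolate (BnSH, KN(SiMe3)2, THF, 0 °C).
- SN2 opening at C4 from the β face should give the storable 4β-benzylsulfanyl-tri-O-benzylepioritin F1.
- F1 is activated in the presence of 11 with the thiophilic salt AgBF4 (THF/CH2Cl2, 0 °C). This is the known orthogonal activation of 4-thio flavan-3-ols beside a 4-oxygenated acceptor, and it releases the same cation in a controlled way to give 15.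

**2. Step 9.** Hydride delivery may show poor facial selectivity, and a cis-bromohydrin cannot close to the oxirane. The basic hydride may also cause loss of HBr.
- The fallback sets out from 6 and comes back at 13.
- NaBH4 (MeOH/THF, 0 °C) gives the (2S,4S)-2,4-cis-flavan-4-ol tribenzyl ether F2.
- MsCl/Et3N (CH2Cl2, 0 °C) eliminates through the mesylate to the (2S)-flav-3-ene tribenzyl ether F3.
- NBS in aqueous THF (0 °C) adds bromine anti to the 2-aryl group and water at benzylic C4 from the opposite face. This anti bromohydroxylation fixes the trans relationship of 13 by mechanism.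

**3. Step 3.** Insertion into the electron-rich, 8-alkoxy-flanked chromone may be sluggish. Protodeboronation may compete, or ring opening may erode the enantiopurity.
- The fallback sets out from 2 and comes back at 6.
- Claisen–Schmidt condensation of 2 with commercial 4-(benzyloxy)benzaldehyde (KOH, EtOH, rt) gives the 2'-hydroxychalcone F4.
- NaOAc in refluxing EtOH cyclises it to the racemic flavanone F5.
- Kinetic resolution by Noyori-type transfer hydrogenation (RuCl[(R,R)-TsDPEN](p-cymene), HCO2H/Et3N, EtOAc, rt) should reduce the (2R) enantiomer to the (2R,4R)-flavan-4-ol F6. F6 is removed by chromatography, which leaves (2S)-6.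

## Further compounds

F1 | step 10 | 4β-benzylsulfanyl-tri-O-benzylepioritin (2α-aryl, 3α-OH, 4β-SBn) | c1cc2c(c(OCc3ccccc3)c1OCc4ccccc4)O[C@H](c5ccc(OCc6ccccc6)cc5)[C@H](O)[C@H]2SCc7ccccc7
F2 | step 9 | (2S,4S)-7,8-bis(benzyloxy)-2-[4-(benzyloxy)phenyl]chroman-4-ol | c1cc2c(c(OCc3ccccc3)c1OCc4ccccc4)O[C@H](c5ccc(OCc6ccccc6)cc5)C[C@@H]2O
F3 | step 9 | (2S)-7,8-bis(benzyloxy)-2-[4-(benzyloxy)phenyl]-2H-chromene | c1cc2c(c(OCc3ccccc3)c1OCc4ccccc4)O[C@H](c5ccc(OCc6ccccc6)cc5)C=C2
F4 | step 3 | (E)-1-[3,4-bis(benzyloxy)-2-hydroxyphenyl]-3-[4-(benzyloxy)phenyl]prop-2-en-1-one | O=C(/C=C/c1ccc(OCc2ccccc2)cc1)c1ccc(OCc2ccccc2)c(OCc2ccccc2)c1O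
F5 | step 3 | racemic 7,8-bis(benzyloxy)-2-[4-(benzyloxy)phenyl]chroman-4-one | c1cc2c(c(OCc3ccccc3)c1OCc4ccccc4)OC(c5ccc(OCc6ccccc6)cc5)CC2=O
F6 | step 3 | (2R,4R)-7,8-bis(benzyloxy)-2-[4-(benzyloxy)phenyl]chroman-4-ol | c1cc2c(c(OCc3ccccc3)c1OCc4ccccc4)O[C@@H](c5ccc(OCc6ccccc6)cc5)C[C@H]2O
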